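Numbering: unit 1 is the 4-methoxyphenyl flavanone (O1, C2, C3, C4; rings A, B, C). Unit 2 is the 4-hydroxyphenyl flavanone (O1'', C2'', C3'', C4''; rings A'', B'', C'').
Retrosynthetic cuts, in order: the five O-benzyl groups; C4''-C3'' of pyranone ring C'' (intramolecular Stetter reaction); the exocyclic C3=C3'' bond (aldol condensation); O1''-C2'' (allylic etherification) and C2-aryl (conjugate arylation of a chromone).
Enabling feature: the ring carbonyls C4 and C4'' are 1,4-related across C3-C3''. A C3''=C3-C4=O enone on ring C therefore offers its β-carbon C3'' to a formyl carbon (the future C4'') that ring A'' and the O1''-C2'' ether hold at six-ring distance. An acyl-anion closure makes ring C'' and the 1,4-diketone together.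
Forward order: rings A/C (chromone), then ring B (flavanone); separately the ring A''-O1''-C2''(ring B'') ether; union at C3=C3''; ring C'' closes last; hydrogenolysis.
Stereochemistry: C2 comes from an enantioselective Pd-catalysed arylation and C2'' from an enantioselective Ir-catalysed etherification. C3'' and C3 both arise in the Stetter step under control of C2'' and C2 (E-alkene, A(1,3) strain, same-face proton transfer), giving the trans unit 2 and the kinetic cis unit 1.

Key step: step 12

Assumption: the face selectivity of the catalysts in steps 3 and 8 is assigned by analogy with the parent substrates of each catalyst family; should either be opposite, the mirror-image ligand is used and the route is otherwise unchanged.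

Step 1
Reactants: 1 2,4,6-trihydroxyacetophenone
Product: 2 1-[2,4-bis(benzyloxy)-6-hydroxyphenyl]ethan-1-one
Conditions: BnBr (2.1 equiv), K2CO3 (2.2 equiv), DMF, 23 °C
Reagents that add atoms: benzyl bromide, BrCc1ccccc1
Why: Williamson ether synthesis; the hydroxyl group that is hydrogen-bonded to the acetyl carbonyl is the least reactive, so two equivalents of halide should stop at the dibenzyl ether.

Step 2
Reactants: 2 1-[2,4-bis(benzyloxy)-6-hydroxyphenyl]ethan-1-one
Product: 4 5,7-bis(benzyloxy)-4H-chromen-4-one, via enaminone 3 (not isolated)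
Conditions: Me2NCH(OMe)2, toluene, 100 °C; concentrate; conc. HCl, CH2Cl2, 40 °C
Reagents that add atoms: N,N-dimethylformamide dimethyl acetal, COC(OC)N(C)C
Why: Enaminone formation at the acetyl methyl group, then acid-induced oxa-Michael addition of the free phenol and loss of dimethylamine, is the standard enaminone route to 2,3-unsubstituted chromones.

Step 3
Reactants: 4 5,7-bis(benzyloxy)-4H-chromen-4-one; 5 4-methoxyphenylboronic acid
Product: 6 (2S)-5,7-bis(benzyloxy)-2-(4-methoxyphenyl)chroman-4-one
Conditions: Pd(OCOCF3)2 (5 mol %), (R)-4-tert-butyl-2-(pyridin-2-yl)-4,5-dihydrooxazole (6 mol %), NH4PF6 (30 mol %), H2O (5 equiv), ClCH2CH2Cl, 60 °C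
Reagents that add atoms: none
Why: Enantioselective conjugate addition of an arylboronic acid to a chromone by a cationic divalent palladium pyridine-oxazoline catalyst; the ligand directs aryl transfer to one face of C2 and so sets 2S, and the nearly neutral medium should keep ring C from opening to the chalcone.

Step 4
Reactants: 7 2,4,6-trihydroxybenzaldehyde
Product: 8 2,4-bis(benzyloxy)-6-hydroxybenzaldehyde
Conditions: BnBr (2.1 equiv), K2CO3 (2.2 equiv), DMF, 23 °C
Reagents that add atoms: benzyl bromide, BrCc1ccccc1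
Why: Williamson ether synthesis; as in step 1, the hydroxyl group chelated to the formyl oxygen should remain free.

Step 5
Reactants: 9 4-(benzyloxy)benzaldehyde
Product: 10 ethyl (E)-3-[4-(benzyloxy)phenyl]prop-2-enoate
Conditions: Ph3P=CHCO2Et, toluene, 80 °C
Reagents that add atoms: ethyl (triphenylphosphoranylidene)acetate, CCOC(=O)C=P(c1ccccc1)(c1ccccc1)c1ccccc1
Why: Wittig olefination with a stabilised ylide, which should give the E-cinnamate.

Step 6
Reactants: 10 ethyl (E)-3-[4-(benzyloxy)phenyl]prop-2-enoate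
Product: 11 (E)-3-[4-(benzyloxy)phenyl]prop-2-en-1-ol
Conditions: i-Bu2AlH (2.2 equiv), CH2Cl2, -78 °C; aq. KNaC4H4O6 (tartrate)
Reagents that add atoms: none
Why: 1,2-Reduction of a conjugated ester by an aluminium hydride, which leaves the alkene geometry and the benzyl ether untouched.

Step 7
Reactants: 11 (E)-3-[4-(benzyloxy)phenyl]prop-2-en-1-ol
Product: 12 (E)-3-[4-(benzyloxy)phenyl]prop-2-en-1-yl methyl carbonate
Conditions: ClCO2Me, pyridine, CH2Cl2, 0 °C
Reagents that add atoms: methyl chloroformate, COC(=O)Cl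
Why: O-Acylation of a primary allylic alcohol installs the leaving group that later releases its own base.

Step 8
Reactants: 8 2,4-bis(benzyloxy)-6-hydroxybenzaldehyde; 12 (E)-3-[4-(benzyloxy)phenyl]prop-2-en-1-yl methyl carbonate
Product: 13 2,4-bis(benzyloxy)-6-{[(1R)-1-[4-(benzyloxy)phenyl]prop-2-en-1-yl]oxy}benzaldehyde
Conditions: [Ir(cod)Cl]2 (2 mol %), (Ra,Rc,Rc)-N,N-bis(1-phenylethyl)dinaphtho[2,1-d:1',2'-f][1,3,2]dioxaphosphepin-4-amine (4 mol %), 1,5,7-triazabicyclo[4.4.0]dec-5-ene (8 mol %, catalyst activation), THF, 23 °C, no stoichiometric base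
Reagents that add atoms: none
Why: Enantioselective iridium-catalysed allylic etherification of a phenol with a linear cinnamyl carbonate; oxygen attacks the cyclometalated Ir-phosphoramidite allyl complex at its aryl-bearing terminus, which gives the branched ether and sets C2'' as R under ligand control, while the methoxide released on ionisation serves as the base.

Step 9
Reactants: 13 2,4-bis(benzyloxy)-6-{[(1R)-1-[4-(benzyloxy)phenyl]prop-2-en-1-yl]oxy}benzaldehyde
Product: 15 2,4-bis(benzyloxy)-6-{[(1S)-1-[4-(benzyloxy)phenyl]-2-oxoethyl]oxy}benzaldehyde, via diol 14 (not isolated)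
Conditions: OsO4 (2 mol %), NaIO4 (4 equiv), 2,6-lutidine (2 equiv), dioxane/H2O 3:1, 23 °C; used crude
Reagents that add atoms: osmium tetroxide, O=[Os](=O)(=O)=O; sodium periodate, [Na+].[O-]I(=O)(=O)=O
Why: Lemieux-Johnson oxidation; the monosubstituted alkene is dihydroxylated and cleaved in one flask under buffered conditions that should spare the benzyl ethers, the aromatic aldehyde and the enolisable stereocentre (same spatial arrangement, descriptor S because the formyl group now outranks the aryl group).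

Step 10
Reactants: 6 (2S)-5,7-bis(benzyloxy)-2-(4-methoxyphenyl)chroman-4-one; 15 2,4-bis(benzyloxy)-6-{[(1S)-1-[4-(benzyloxy)phenyl]-2-oxoethyl]oxy}benzaldehyde
Product: 17 (2S,3R)-5,7-bis(benzyloxy)-3-{(2S)-2-[3,5-bis(benzyloxy)-2-formylphenoxy]-2-[4-(benzyloxy)phenyl]-1-hydroxyethyl}-2-(4-methoxyphenyl)chroman-4-one (carbinol epimers), via boron enolate 16 (not isolated)
Conditions: 6, Bu2BOTf (1.2 equiv), i-Pr2NEt (1.4 equiv), CH2Cl2, -78 to 0 °C; 15, -78 °C; pH 7 buffer/MeOH work-up without peroxide
Reagents that add atoms: none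
Why: Boron-mediated aldol addition; the non-basic enolate should add to the aliphatic formyl group faster than it enolises it and should ignore the doubly ortho-substituted, donor-rich aromatic aldehyde, attack anti to the C2 aryl group gives the 2,3-trans adduct, and both new centres are erased in step 11.

Step 11
Reactants: 17 (2S,3R)-aldol adduct (carbinol epimers)
Product: 19 (2R,3E)-5,7-bis(benzyloxy)-3-{(2R)-2-[3,5-bis(benzyloxy)-2-formylphenoxy]-2-[4-(benzyloxy)phenyl]ethylidene}-2-(4-methoxyphenyl)chroman-4-one, via mesylate 18 (not isolated)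
Conditions: MsCl (1.5 equiv), Et3N (4 equiv), CH2Cl2, -20 to 23 °C
Reagents that add atoms: none
Why: Mesylation and E1cB elimination through the C3 enolate; the E-alkylidene ketone (chain anti to the C4 carbonyl) is the preferred geometry of 3-alkylidenechromanones, and once C3 is sp2 the C2 centre (unchanged in space, descriptor R because C3 now outranks the aryl group) can no longer racemise by retro-oxa-Michael opening.

Step 12
Reactants: 19 (2R,3E)-alkylidene flavanone aldehyde
Product: 21 (2S,3S,2''R,3''S)-5,7,5'',7'',4'''-pentakis(benzyloxy)-4'-methoxy-3,3''-biflavanone, via Breslow intermediate 20 (not isolated)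
Conditions: 2-(pentafluorophenyl)-6,7-dihydro-5H-pyrrolo[2,1-c][1,2,4]triazol-2-ium tetrafluoroborate (20 mol %), KN(SiMe3)2 (20 mol %), toluene, 23 °C, HN(SiMe3)2 removed in vacuo; then 19, toluene, 23 to 40 °C
Reagents that add atoms: none
Why: The triazolylidene adds to the only formyl group, a proton shift gives the Breslow enaminol 20 (an acyl anion equivalent at C4''), this attacks the β-carbon C3'' of the C3''=C3-C4=O enone, the C3 enolate is protonated and the carbene is expelled, which is the intramolecular Stetter reaction of a 2-(allyloxy)benzaldehyde with an α,β-disubstituted exocyclic Michael acceptor, the classical chroman-4-one closure. Ring C'' closes in the 6-exo-trig mode. C3'' is controlled by C2'': A(1,3) strain with ring carbon C2, which is cis to C2'' on the E-alkene, holds H-C2'' in the alkene plane, so that in the 2''R series O1'' and the tethered nucleophile lie on the face that gives 3''S, the trans-2'',3'' (diequatorial) ring. C3 is controlled twice in the same sense: the same strain forces the 4-methoxyphenyl group at C2 axial onto the opposite face, and the proton passes within the adduct from the carbinol O-H to the face on which the C-C bond has just formed (net syn addition to the E-alkene), which places H-3 anti to that aryl group and gives the kinetic 2,3-cis (3S) unit. The step needs 1,4- rather than 1,2-attack, no epimerisation at C3 or C3'' and no loss of C2 or C2''; the fixed s-cis enone and the six-membered transition state secure the first, the amine-free carbene solution the second, and the sp2 C3, which blocks opening of ring C until the last proton transfer, the third.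

Step 13
Reactants: 21 pentabenzyl ether of the target
Product: 22 (2S,3S,2''R,3''S)-5,7,5'',7'',4'''-pentahydroxy-4'-methoxy-3,3''-biflavanone (CNP0196568.4)
Conditions: H2 (1 atm), Pd/C (10 wt %), EtOAc/MeOH 1:1, 23 °C
Reagents that add atoms: none
Why: Hydrogenolysis of the five benzyl ethers under neutral conditions; no acid or base is present that could enolise C3 or C3'' or open rings C and C'', so all four stereocentres should be retained and the methyl ether stays.

Compound list
1 | 2,4,6-trihydroxyacetophenone | CC(=O)c1c(O)cc(O)cc1O | starting material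
2 | 1-[2,4-bis(benzyloxy)-6-hydroxyphenyl]ethan-1-one | CC(=O)c1c(O)cc(OCc2ccccc2)cc1OCc1ccccc1 | intermediate
3 | (E)-1-[2,4-bis(benzyloxy)-6-hydroxyphenyl]-3-(dimethylamino)prop-2-en-1-one | CN(C)/C=C/C(=O)c1c(O)cc(OCc2ccccc2)cc1OCc1ccccc1 | intermediate
4 | 5,7-bis(benzyloxy)-4H-chromen-4-one | O=c1ccoc2cc(OCc3ccccc3)cc(OCc3ccccc3)c12 | intermediate
5 | 4-methoxyphenylboronic acid | COc1ccc(B(O)O)cc1 | starting material
6 | (2S)-5,7-bis(benzyloxy)-2-(4-methoxyphenyl)chroman-4-one | COc1ccc([C@H]2Oc3cc(OCc4ccccc4)cc(OCc4ccccc4)c3C(=O)C2)cc1 | intermediate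
7 | 2,4,6-trihydroxybenzaldehyde | O=Cc1c(O)cc(O)cc1O | starting material
8 | 2,4-bis(benzyloxy)-6-hydroxybenzaldehyde | O=Cc1c(O)cc(OCc2ccccc2)cc1OCc1ccccc1 | intermediate
9 | 4-(benzyloxy)benzaldehyde | O=Cc1ccc(OCc2ccccc2)cc1 | starting material
10 | ethyl (E)-3-[4-(benzyloxy)phenyl]prop-2-enoate | CCOC(=O)/C=C/c1ccc(OCc2ccccc2)cc1 | intermediate
11 | (E)-3-[4-(benzyloxy)phenyl]prop-2-en-1-ol | OC/C=C/c1ccc(OCc2ccccc2)cc1 | intermediate
12 | (E)-3-[4-(benzyloxy)phenyl]prop-2-en-1-yl methyl carbonate | COC(=O)OC/C=C/c1ccc(OCc2ccccc2)cc1 | intermediate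
13 | 2,4-bis(benzyloxy)-6-{[(1R)-1-[4-(benzyloxy)phenyl]prop-2-en-1-yl]oxy}benzaldehyde | C=C[C@@H](Oc1cc(OCc2ccccc2)cc(OCc2ccccc2)c1C=O)c1ccc(OCc2ccccc2)cc1 | intermediate
14 | 2,4-bis(benzyloxy)-6-{[(1S)-1-[4-(benzyloxy)phenyl]-2,3-dihydroxypropyl]oxy}benzaldehyde (epimers at the secondary carbinol) | OCC(O)[C@@H](Oc1cc(OCc2ccccc2)cc(OCc2ccccc2)c1C=O)c1ccc(OCc2ccccc2)cc1 | intermediate
15 | 2,4-bis(benzyloxy)-6-{[(1S)-1-[4-(benzyloxy)phenyl]-2-oxoethyl]oxy}benzaldehyde | O=C[C@@H](Oc1cc(OCc2ccccc2)cc(OCc2ccccc2)c1C=O)c1ccc(OCc2ccccc2)cc1 | intermediate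
16 | (2S)-5,7-bis(benzyloxy)-4-[(dibutylboranyl)oxy]-2-(4-methoxyphenyl)-2H-chromene | COc1ccc([C@H]2Oc3cc(OCc4ccccc4)cc(OCc4ccccc4)c3C(OB(CCCC)CCCC)=C2)cc1 | intermediate
17 | (2S,3R)-aldol adduct of 6 and 15, 2,3-trans, epimers at the carbinol carbon, (S) at the aryloxy carbon | COc1ccc([C@H]2Oc3cc(OCc4ccccc4)cc(OCc4ccccc4)c3C(=O)[C@@H]2C(O)[C@@H](Oc2cc(OCc3ccccc3)cc(OCc3ccccc3)c2C=O)c2ccc(OCc3ccccc3)cc2)cc1 | intermediate
18 | methanesulfonate of 17 | COc1ccc([C@H]2Oc3cc(OCc4ccccc4)cc(OCc4ccccc4)c3C(=O)[C@@H]2C(OS(C)(=O)=O)[C@@H](Oc2cc(OCc3ccccc3)cc(OCc3ccccc3)c2C=O)c2ccc(OCc3ccccc3)cc2)cc1 | intermediate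
19 | (2R,3E)-5,7-bis(benzyloxy)-3-{(2R)-2-[3,5-bis(benzyloxy)-2-formylphenoxy]-2-[4-(benzyloxy)phenyl]ethylidene}-2-(4-methoxyphenyl)chroman-4-one | COc1ccc([C@H]2Oc3cc(OCc4ccccc4)cc(OCc4ccccc4)c3C(=O)/C2=C/[C@@H](Oc2cc(OCc3ccccc3)cc(OCc3ccccc3)c2C=O)c2ccc(OCc3ccccc3)cc2)cc1 | intermediate
20 | Breslow enaminol formed from the formyl group of 19 and the triazolylidene | COc1ccc([C@H]2Oc3cc(OCc4ccccc4)cc(OCc4ccccc4)c3C(=O)/C2=C/[C@@H](Oc2cc(OCc3ccccc3)cc(OCc3ccccc3)c2C(O)=C2N(c3c(F)c(F)c(F)c(F)c3F)N=C3CCCN23)c2ccc(OCc3ccccc3)cc2)cc1 | intermediate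
21 | (2S,3S,2''R,3''S)-5,7,5'',7'',4'''-pentakis(benzyloxy)-4'-methoxy-3,3''-biflavanone | COc1ccc([C@H]2Oc3cc(OCc4ccccc4)cc(OCc4ccccc4)c3C(=O)[C@H]2[C@@H]2C(=O)c3c(OCc4ccccc4)cc(OCc4ccccc4)cc3O[C@H]2c2ccc(OCc3ccccc3)cc2)cc1 | intermediate
22 | (2S,3S,2''R,3''S)-5,7,5'',7'',4'''-pentahydroxy-4'-methoxy-3,3''-biflavanone (unit 1 cis, unit 2 trans) | COc1ccc([C@H]2Oc3cc(O)cc(O)c3C(=O)[C@H]2[C@@H]2C(=O)c3c(O)cc(O)cc3O[C@H]2c2ccc(O)cc2)cc1 | target

Total step count: 13. Longest linear sequence: 9 steps (steps 5 to 13).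

Steps most likely to fail

Step 12. The carbene may add too slowly to the doubly ortho-substituted, electron-rich formyl group. The basic carbene may also epimerise the kinetic C3 centre or deprotonate the γ-position C2''.
The fallback replaces polar umpolung by a neutral acyl radical closure. It sets out from 19 and comes back at 21.
- Pinnick oxidation (NaClO2, NaH2PO4, 2-methyl-2-butene, t-BuOH/H2O) of the formyl group would give the carboxylic acid F1.
- N-(phenylseleno)phthalimide and Bu3P in CH2Cl2 would convert it into the Se-phenyl selenoester F2.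
- (Me3Si)3SiH with Et3B/air in toluene at 23 °C would generate the aroyl radical. Its 6-exo addition to C3'' follows the same A(1,3) bias, and hydrogen abstraction at C3 anti to the axial aryl group should lead to 21.

Step 10 (with step 11). Three processes threaten it: loss of configuration at the α-aryloxy-α-aryl aldehyde carbon by enolisation, competing attack at the aromatic formyl group, and drift of the exocyclic alkene into ring C (flavone formation) during elimination.
The fallback makes the C3=C3'' bond by olefin metathesis and never passes through the labile dialdehyde. It sets out from 6 (through 16) and 13 and comes back at 19.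
- Enolate 16 is treated with dimethyl(methylidene)ammonium iodide to give the Mannich base F3.
- MeI gives the methiodide F4.
- Aqueous NaHCO3 eliminates trimethylamine to give the 3-methylideneflavanone F5.
- Cross metathesis of F5 with 13 (second-generation Hoveyda-Grubbs catalyst, CH2Cl2, 40 °C) should give the E-trisubstituted enone 19.

Step 8. The chelated formyl phenoxide is a weak nucleophile. The product can also re-ionise at its electron-rich benzylic carbon, which would erode both branched selectivity and enantiomeric purity.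
The fallback forms the aryl-oxygen bond instead of the alkyl-oxygen bond. It sets out from 9 and comes back at 13.
- CH2=CHMgBr adds to 9 to give the racemic allylic alcohol F6.
- Candida antarctica lipase B and vinyl acetate should acylate the R enantiomer to the acetate F7.
- F7 is separated and methanolysed (K2CO3, MeOH) to the (R)-alcohol F8.
- 2,4,6-Trifluorobenzaldehyde and two equivalents of NaOCH2Ph in DMF would give the fluoroaldehyde F9.
- The sodium alkoxide of F8 (NaH, THF) displaces the remaining ortho fluoride of F9 by SNAr. The C-O bond of the stereocentre is untouched, and the product is 13.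

Further compounds
F1 | step 12 | 2,4-bis(benzyloxy)-6-aryloxybenzoic acid corresponding to 19 (CHO oxidised to CO2H) | COc1ccc([C@H]2Oc3cc(OCc4ccccc4)cc(OCc4ccccc4)c3C(=O)/C2=C/[C@@H](Oc2cc(OCc3ccccc3)cc(OCc3ccccc3)c2C(=O)O)c2ccc(OCc3ccccc3)cc2)cc1
F2 | step 12 | Se-phenyl selenoester of F1 | COc1ccc([C@H]2Oc3cc(OCc4ccccc4)cc(OCc4ccccc4)c3C(=O)/C2=C/[C@@H](Oc2cc(OCc3ccccc3)cc(OCc3ccccc3)c2C(=O)[Se]c2ccccc2)c2ccc(OCc3ccccc3)cc2)cc1
F3 | step 10 | (2S,3R)-5,7-bis(benzyloxy)-3-[(dimethylamino)methyl]-2-(4-methoxyphenyl)chroman-4-one | COc1ccc([C@H]2Oc3cc(OCc4ccccc4)cc(OCc4ccccc4)c3C(=O)[C@@H]2CN(C)C)cc1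
F4 | step 10 | methiodide of F3 | COc1ccc([C@H]2Oc3cc(OCc4ccccc4)cc(OCc4ccccc4)c3C(=O)[C@@H]2C[N+](C)(C)C)cc1.[I-]
F5 | step 10 | (2R)-5,7-bis(benzyloxy)-2-(4-methoxyphenyl)-3-methylidenechroman-4-one | COc1ccc([C@H]2Oc3cc(OCc4ccccc4)cc(OCc4ccccc4)c3C(=O)C2=C)cc1
F6 | step 8 | rac-1-[4-(benzyloxy)phenyl]prop-2-en-1-ol | C=CC(O)c1ccc(OCc2ccccc2)cc1
F7 | step 8 | (1R)-1-[4-(benzyloxy)phenyl]prop-2-en-1-yl acetate | C=C[C@@H](OC(C)=O)c1ccc(OCc2ccccc2)cc1
F8 | step 8 | (1R)-1-[4-(benzyloxy)phenyl]prop-2-en-1-ol | C=C[C@@H](O)c1ccc(OCc2ccccc2)cc1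
F9 | step 8 | 2,4-bis(benzyloxy)-6-fluorobenzaldehyde | O=Cc1c(F)cc(OCc2ccccc2)cc1OCc1ccccc1
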